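**Assumption:** the target has no stereocentre, so no stereocontrol is needed; it is drawn as the free bis(hydrogen sulfate), so the last step ends with an exchange of the counter-ions for H+.

## Retrosynthetic overview

1. Target 9 ⇐ bis(tetrabutylammonium) ketal 7, by hydrogenolysis of the catechol diphenylmethylene ketal and H+ exchange.
2. C3–O bond and 3-O-sulfate of 7 ⇐ flavone 4, by a one-pot formal C3–H sulfatoxylation: dioxirane epoxidation of C2=C3 (C–O bond formation), then SO3-induced eliminative opening of the epoxide.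
3. 7-O-sulfate of 4 ⇐ ketal 2, by sulfation of its only unchelated phenol.
4. Ketal 2 ⇐ luteolin 1 + dichlorodiphenylmethane.
5. No ring of the target is built: A, B and C rings come intact from luteolin. The only ring formed on the way is the transient oxirane.

## Route

**Step 1**
Reactants: 1 luteolin
Product: 2 2-(2,2-diphenyl-1,3-benzodioxol-5-yl)-5,7-dihydroxy-4H-chromen-4-one
Conditions: Ph2CCl2 (1.5 equiv), Ph2O, 175 °C, 30 min
Reagents that add atoms: dichlorodiphenylmethane, ClC(Cl)(c1ccccc1)c1ccccc1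
Why: Ketalisation by double substitution at the gem-dichloride closes a five-membered 1,3-benzodioxole only on the vicinal 3',4'-diol, the standard catechol protection of quercetin-type flavonoids, so the 5- and 7-OH stay free.

**Step 2**
Reactants: 2 2-(2,2-diphenyl-1,3-benzodioxol-5-yl)-5,7-dihydroxy-4H-chromen-4-one
Product: 4 tetrabutylammonium 2-(2,2-diphenyl-1,3-benzodioxol-5-yl)-5-hydroxy-4-oxo-4H-chromen-7-yl sulfate, via pyridinium 7-sulfate salt 3 (not isolated)
Conditions: SO3·pyridine (1.3 equiv), pyridine, 0 °C → rt; then aq. Bu4NOH (1.0 equiv), CH2Cl2 extraction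
Reagents that add atoms: sulfur trioxide–pyridine complex, O=S(=O)([O-])[n+]1ccccc1; tetrabutylammonium hydroxide, CCCC[N+](CCCC)(CCCC)CCCC.[OH-]
Why: O-sulfation with a sulfur trioxide–amine complex takes the 7-OH, the most acidic and only unchelated phenol, while the 5-OH is held in the hydrogen bond to C4=O and does not sulfate under these conditions; Bu4N+ makes the salt soluble in organic solvents.

**Step 3**
Reactants: 4 tetrabutylammonium 2-(2,2-diphenyl-1,3-benzodioxol-5-yl)-5-hydroxy-4-oxo-4H-chromen-7-yl sulfate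
Product: 7 bis(tetrabutylammonium) 2-(2,2-diphenyl-1,3-benzodioxol-5-yl)-5-hydroxy-4-oxo-4H-chromene-3,7-diyl bis(sulfate), via 2,3-epoxide 5 (not isolated), via pyridinium tetrabutylammonium 3,7-disulfate 6 (not isolated)
Conditions: DMDO (3 equiv, ca. 0.07 M in acetone), CH2Cl2, 0 °C → rt, dark; evaporate at ≤ 20 °C; then SO3·pyridine (1.5 equiv), MeCN, 0 °C → rt; then aq. Bu4NOH (1.0 equiv), CH2Cl2 extraction
Reagents that add atoms: dimethyldioxirane, CC1(C)OO1; sulfur trioxide–pyridine complex, O=S(=O)([O-])[n+]1ccccc1; tetrabutylammonium hydroxide, CCCC[N+](CCCC)(CCCC)CCCC.[OH-]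
Why: Proposed new method: a formal C3–H sulfatoxylation of a flavone in which dimethyldioxirane first transfers oxygen to C2=C3 (flavone epoxidation, which makes the C3–O bond; the two transient stereocentres are cis by ring fusion, racemic, and erased again), and SO3·pyridine then sulfonates the epoxide oxygen, the C2–O bond ionises to the oxocarbenium ion stabilised by O1 and the aryl group, and pyridine removes H-3 to give the aromatic pyranone 3-O-sulfate directly (if the acid-labile epoxide first isomerises to the 3-ol, the same reagent sulfates it to the same product); the closest known reactions are SO3 insertion into simple epoxides to give cyclic sulfates and the acid-catalysed isomerisation of flavone epoxides to flavonols.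

**Step 4**
Reactants: 7 bis(tetrabutylammonium) 2-(2,2-diphenyl-1,3-benzodioxol-5-yl)-5-hydroxy-4-oxo-4H-chromene-3,7-diyl bis(sulfate)
Product: 9 quercetin 3,7-di-O-sulfate, via bis(tetrabutylammonium) quercetin 3,7-disulfate 8 (not isolated)
Conditions: H2 (1 atm), 10% Pd/C, THF–MeOH 1:1, rt; filter; then Dowex 50WX8 (H+ form), H2O–MeOH, 0 °C, freeze-dry at once
Reagents that add atoms: none
Why: Hydrogenolysis of the two doubly benzylic C–O bonds of the diphenylmethylene ketal frees the catechol under neutral conditions that aryl sulfate monoesters tolerate (as in debenzylation of flavonoid sulfates), and cold strong-acid cation exchange replaces Bu4N+ by H+ to give the drawn acid form.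

## Compound list

1 | luteolin | O=c1cc(-c2ccc(O)c(O)c2)oc2cc(O)cc(O)c12 | starting material
2 | 2-(2,2-diphenyl-1,3-benzodioxol-5-yl)-5,7-dihydroxy-4H-chromen-4-one (3',4'-O-diphenylmethylene-luteolin) | O=c1cc(-c2ccc3OC(c4ccccc4)(c4ccccc4)Oc3c2)oc2cc(O)cc(O)c12 | intermediate
3 | pyridinium 2-(2,2-diphenyl-1,3-benzodioxol-5-yl)-5-hydroxy-4-oxo-4H-chromen-7-yl sulfate | O=c1cc(-c2ccc3OC(c4ccccc4)(c4ccccc4)Oc3c2)oc2cc(OS(=O)(=O)[O-])cc(O)c12.c1cc[nH+]cc1 | intermediate
4 | tetrabutylammonium 2-(2,2-diphenyl-1,3-benzodioxol-5-yl)-5-hydroxy-4-oxo-4H-chromen-7-yl sulfate | O=c1cc(-c2ccc3OC(c4ccccc4)(c4ccccc4)Oc3c2)oc2cc(OS(=O)(=O)[O-])cc(O)c12.CCCC[N+](CCCC)(CCCC)CCCC | intermediate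
5 | 2,3-epoxide of 4 (2,3-epoxyflavanone, epoxide cis-fused to the pyranone ring; racemic, one enantiomer drawn) | O=C1[C@H]2O[C@@]2(c3ccc4OC(c5ccccc5)(c5ccccc5)Oc4c3)Oc3cc(OS(=O)(=O)[O-])cc(O)c13.CCCC[N+](CCCC)(CCCC)CCCC | intermediate
6 | pyridinium tetrabutylammonium 2-(2,2-diphenyl-1,3-benzodioxol-5-yl)-5-hydroxy-4-oxo-4H-chromene-3,7-diyl bis(sulfate) | O=c1c(OS(=O)(=O)[O-])c(-c2ccc3OC(c4ccccc4)(c4ccccc4)Oc3c2)oc2cc(OS(=O)(=O)[O-])cc(O)c12.CCCC[N+](CCCC)(CCCC)CCCC.c1cc[nH+]cc1 | intermediate
7 | bis(tetrabutylammonium) 2-(2,2-diphenyl-1,3-benzodioxol-5-yl)-5-hydroxy-4-oxo-4H-chromene-3,7-diyl bis(sulfate) | O=c1c(OS(=O)(=O)[O-])c(-c2ccc3OC(c4ccccc4)(c4ccccc4)Oc3c2)oc2cc(OS(=O)(=O)[O-])cc(O)c12.CCCC[N+](CCCC)(CCCC)CCCC.CCCC[N+](CCCC)(CCCC)CCCC | intermediate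
8 | bis(tetrabutylammonium) quercetin 3,7-di-O-sulfate | O=c1c(OS(=O)(=O)[O-])c(-c2ccc(O)c(O)c2)oc2cc(OS(=O)(=O)[O-])cc(O)c12.CCCC[N+](CCCC)(CCCC)CCCC.CCCC[N+](CCCC)(CCCC)CCCC | intermediate
9 | quercetin 3,7-di-O-sulfate (achiral) | O=c1c(OS(=O)(=O)O)c(-c2ccc(O)c(O)c2)oc2cc(OS(=O)(=O)O)cc(O)c12 | target

## Step count

Total steps: 4. Longest linear sequence: 4.

## Steps most likely to fail

**Step 3 (the proposed new step).** The dioxirane may attack the ring carrying the free, chelated 5-OH instead of C2=C3, and the SO3-induced opening may stop at the 3-ol or give mixtures. The fallback uses known chemistry only, sets out from 2 and comes back at 7. Compound 2 is acetylated (Ac2O, pyridine, DMAP, 60 °C) to 5,7-di-O-acetyl-3',4'-O-(diphenylmethylene)luteolin F1, so that no free phenol meets the oxidant. DMDO in acetone/CH2Cl2 gives the 2,3-epoxide of the diacetate F2, which is not isolated but isomerised with catalytic p-TsOH in CH2Cl2 to 5,7-di-O-acetyl-3',4'-O-(diphenylmethylene)quercetin F3; this is the established two-stage conversion of flavones into flavonols. K2CO3 in MeOH under argon removes both acetates to give 3',4'-O-(diphenylmethylene)quercetin F4. Conventional O-sulfation of its 3- and 7-OH with Bu4NHSO4/DCC in pyridine (the chelated 5-OH does not react) gives 7 directly as the bis(tetrabutylammonium) salt.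

**Step 2.** Mono-sulfation may give mixtures of unreacted, mono- and bis-sulfated material, and the amphiphilic salt may be hard to purify. The fallback installs the sulfate in protected, neutral form; it sets out from 2 and comes back at 4. Compound 2 is treated with 2,2,2-trichloroethyl chlorosulfate (Et3N, DMAP, THF, 0 °C → rt) to give 2,2,2-trichloroethyl 2-(2,2-diphenyl-1,3-benzodioxol-5-yl)-5-hydroxy-4-oxo-4H-chromen-7-yl sulfate F5, a sulfate diester that can be purified on silica. Zn/HCO2NH4 in MeOH unmasks it by reductive fragmentation to the ammonium 2-(2,2-diphenyl-1,3-benzodioxol-5-yl)-5-hydroxy-4-oxo-4H-chromen-7-yl sulfate F6, and aqueous Bu4NOH with CH2Cl2 extraction converts this into 4.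

**Step 4.** The hydrogenolysis itself has precedent, but a flavonol 3-sulfate in its free acid form is prone to acid-promoted hydrolysis in water, so the aqueous resin exchange can cost the 3-sulfate. The fallback liberates the acid without water; it sets out from 8 and comes back at 9. After hydrogenolysis and filtration the solvent is removed and crude 8 is taken up in dry MeCN/CH2Cl2 at −30 °C. TfOH (2.0 equiv) protonates both sulfate groups in a medium without a hydroxylic nucleophile; the very polar free acid 9 precipitates and is filtered off cold, while tetrabutylammonium triflate stays in solution. No new compound is made on this way.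

## Further compounds

F1 | step 3 | 5,7-di-O-acetyl-3',4'-O-(diphenylmethylene)luteolin | O=c1cc(-c2ccc3OC(c4ccccc4)(c4ccccc4)Oc3c2)oc2cc(OC(C)=O)cc(OC(C)=O)c12
F2 | step 3 | 2,3-epoxide of the diacetate (cis-fused; racemic, one enantiomer drawn) | O=C1[C@H]2O[C@@]2(c3ccc4OC(c5ccccc5)(c5ccccc5)Oc4c3)Oc3cc(OC(C)=O)cc(OC(C)=O)c13
F3 | step 3 | 5,7-di-O-acetyl-3',4'-O-(diphenylmethylene)quercetin | O=c1c(O)c(-c2ccc3OC(c4ccccc4)(c4ccccc4)Oc3c2)oc2cc(OC(C)=O)cc(OC(C)=O)c12
F4 | step 3 | 3',4'-O-(diphenylmethylene)quercetin | O=c1c(O)c(-c2ccc3OC(c4ccccc4)(c4ccccc4)Oc3c2)oc2cc(O)cc(O)c12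
F5 | step 2 | 2,2,2-trichloroethyl 2-(2,2-diphenyl-1,3-benzodioxol-5-yl)-5-hydroxy-4-oxo-4H-chromen-7-yl sulfate | O=c1cc(-c2ccc3OC(c4ccccc4)(c4ccccc4)Oc3c2)oc2cc(OS(=O)(=O)OCC(Cl)(Cl)Cl)cc(O)c12
F6 | step 2 | ammonium 2-(2,2-diphenyl-1,3-benzodioxol-5-yl)-5-hydroxy-4-oxo-4H-chromen-7-yl sulfate | O=c1cc(-c2ccc3OC(c4ccccc4)(c4ccccc4)Oc3c2)oc2cc(OS(=O)(=O)[O-])cc(O)c12.[NH4+]
F0 | step 4 | none | none
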